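## Retrosynthetic overview

1. Last disconnection: the O10–C3 bond. The 3(2H)-furanone and its 3,10-oxygen bridge come from a transannular C–O closure of the C10 tertiary hydroxyl onto a ten-membered γ-hydroxy ynone.
2. Ten-membered carbocycle: the C3–C4 bond, by intramolecular Nozaki–Hiyama–Kishi coupling of a (Z)-vinyl iodide with an ynal, followed by oxidation of the new carbinol.
3. Seco chain: (Z)-iodo-olefination at C5 (sets C4=C5), angelate on O8, alkynyl Grignard addition to a C10 methyl ketone (sets C10), proline aldol of acetone with a lactone aldehyde (sets C8).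
4. The γ-lactone carrying C6, C7 and C11 comes from (S)-5-(hydroxymethyl)furan-2(5H)-one by anti conjugate vinyl addition, anti methylation and ozonolysis.
5. Ring order: γ-lactone (chiral pool) → ten-membered carbocycle → furanone ring by the C–O closure.

Assumption: the target SMILES is read as (4Z,6R,7R,8R,10R,11S) with a (Z)-2-methylbut-2-enoate (angelate) ester; atom labels C1–C15 follow germacrane numbering (C1 ring ketone, C3 enol-ether carbon, C6 lactone carbinol, C8 ester carbinol, C10 quaternary carbon, C11 lactone α-carbon).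

## Route

Step 1
Reactants: 1 (S)-5-(hydroxymethyl)furan-2(5H)-one
Product: 2 (S)-5-{[(tert-butyldimethylsilyl)oxy]methyl}furan-2(5H)-one
Conditions: TBSCl, imidazole, CH2Cl2, 0 °C → rt
Reagents that add atoms: tert-butyldimethylsilyl chloride (TBSCl), CC(C)(C)[Si](C)(C)Cl
Why: Imidazole-promoted silylation (silyl ether protection) masks the primary hydroxyl and installs the bulky C5 substituent that will direct the conjugate addition, without touching the stereocentre (C6 of the target).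

Step 2
Reactants: 2 (S)-5-{[(tert-butyldimethylsilyl)oxy]methyl}furan-2(5H)-one
Product: 4 (3S,4S,5S)-5-{[(tert-butyldimethylsilyl)oxy]methyl}-4-ethenyl-3-methyloxolan-2-one, via magnesium enolate 3 (not isolated)
Conditions: CH2=CHMgBr, CuBr·SMe2 (10 mol %), THF, −78 °C; then MeI, DMPU, −78 → 0 °C
Reagents that add atoms: vinylmagnesium bromide, C=C[Mg]Br; iodomethane, CI
Why: Copper-catalysed 1,4-addition of the vinyl Grignard reagent occurs anti to the silyloxymethyl group and sets C7, and enolate 3 is then C-methylated anti to the new vinyl group (tandem conjugate addition–enolate alkylation), which sets C11 and gives the all-trans lactone.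

Step 3
Reactants: 4 (3S,4S,5S)-5-{[(tert-butyldimethylsilyl)oxy]methyl}-4-ethenyl-3-methyloxolan-2-one
Product: 6 (2S,3S,4S)-2-{[(tert-butyldimethylsilyl)oxy]methyl}-4-methyl-5-oxooxolane-3-carbaldehyde, via ozonide 5 (not isolated)
Conditions: O3, CH2Cl2, −78 °C; then Me2S, −78 °C → rt
Reagents that add atoms: ozone, [O-][O+]=O
Why: Ozonolysis of the only C=C bond with reductive work-up unveils the C8 aldehyde while the silyl ether and lactone are inert, and the all-trans C6/C7/C11 array is the thermodynamically preferred one so the α-formyl centre is not at risk.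

Step 4
Reactants: 6 (2S,3S,4S)-2-{[(tert-butyldimethylsilyl)oxy]methyl}-4-methyl-5-oxooxolane-3-carbaldehyde; 7 acetone
Product: 8 (3S,4R,5S)-5-{[(tert-butyldimethylsilyl)oxy]methyl}-4-[(1R)-1-hydroxy-3-oxobutyl]-3-methyloxolan-2-one
Conditions: L-proline (30 mol %), acetone/DMSO (1:4), rt
Reagents that add atoms: none
Why: The proline-catalysed direct intermolecular aldol reaction (enamine catalysis) delivers the acetone enamine to the Re face of the α-branched aldehyde under catalyst control, which sets (8R) as it does for simple α-branched aldehydes, while the large excess of acetone suppresses self-condensation of 6.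

Step 5
Reactants: 8 (3S,4R,5S)-5-{[(tert-butyldimethylsilyl)oxy]methyl}-4-[(1R)-1-hydroxy-3-oxobutyl]-3-methyloxolan-2-one; 9 3,3-diethoxyprop-1-yne
Product: 11 (3S,4R,5S)-5-{[(tert-butyldimethylsilyl)oxy]methyl}-4-[(1R,3R)-6,6-diethoxy-1,3-dihydroxy-3-methylhex-4-yn-1-yl]-3-methyloxolan-2-one, via alkynylmagnesium bromide 10 (not isolated)
Conditions: 9, EtMgBr, THF, 0 °C → rt; then 8 (3 equiv of 10), THF/CH2Cl2, −78 → −30 °C; aq. NH4Cl
Reagents that add atoms: none
Why: Grignard 1,2-addition to the methyl ketone proceeds through the six-membered magnesium chelate of the C8 alkoxide and the C10 carbonyl (chelation-controlled 1,3-induction, external attack trans to the C8 substituent) to give the 8,10-anti diol, i.e. (10R), while the weakly nucleophilic alkynyl reagent spares the lactone at low temperature and any minor C10 epimer is removed by chromatography.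

Step 6
Reactants: 11 (3S,4R,5S)-5-{[(tert-butyldimethylsilyl)oxy]methyl}-4-[(1R,3R)-6,6-diethoxy-1,3-dihydroxy-3-methylhex-4-yn-1-yl]-3-methyloxolan-2-one; 12 angelic acid
Product: 14 (1R,3R)-1-[(2S,3R,4S)-2-{[(tert-butyldimethylsilyl)oxy]methyl}-4-methyl-5-oxooxolan-3-yl]-6,6-diethoxy-3-hydroxy-3-methylhex-4-yn-1-yl (2Z)-2-methylbut-2-enoate, via mixed anhydride 13 (not isolated)
Conditions: 12, 2,4,6-Cl3C6H2COCl, Et3N, toluene, rt; then 11, toluene, 80 °C
Reagents that add atoms: none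
Why: Yamaguchi-type acylation through mixed anhydride 13 without DMAP esterifies only the secondary C8 hydroxyl (the tertiary propargylic C10 hydroxyl does not react), keeps the Z geometry of the angelate and retains configuration at C8.

Step 7
Reactants: 14 (1R,3R)-1-[(2S,3R,4S)-2-{[(tert-butyldimethylsilyl)oxy]methyl}-4-methyl-5-oxooxolan-3-yl]-6,6-diethoxy-3-hydroxy-3-methylhex-4-yn-1-yl (2Z)-2-methylbut-2-enoate
Product: 15 (1R,3R)-6,6-diethoxy-3-hydroxy-1-[(2S,3R,4S)-2-(hydroxymethyl)-4-methyl-5-oxooxolan-3-yl]-3-methylhex-4-yn-1-yl (2Z)-2-methylbut-2-enoate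
Conditions: HF·pyridine, pyridine, THF, 0 °C → rt
Reagents that add atoms: none
Why: Buffered fluoride desilylation cleaves the primary silyl ether while the propargylic diethyl acetal, both esters and the tertiary alcohol survive.

Step 8
Reactants: 15 (1R,3R)-6,6-diethoxy-3-hydroxy-1-[(2S,3R,4S)-2-(hydroxymethyl)-4-methyl-5-oxooxolan-3-yl]-3-methylhex-4-yn-1-yl (2Z)-2-methylbut-2-enoate
Product: 16 (1R,3R)-6,6-diethoxy-1-[(2S,3R,4S)-2-formyl-4-methyl-5-oxooxolan-3-yl]-3-hydroxy-3-methylhex-4-yn-1-yl (2Z)-2-methylbut-2-enoate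
Conditions: Dess–Martin periodinane, CH2Cl2, 0 °C → rt
Reagents that add atoms: none
Why: Dess–Martin oxidation converts the primary alcohol to the C5 aldehyde under near-neutral conditions that neither epimerise C6 nor touch the tertiary alcohol.

Step 9
Reactants: 16 (1R,3R)-6,6-diethoxy-1-[(2S,3R,4S)-2-formyl-4-methyl-5-oxooxolan-3-yl]-3-hydroxy-3-methylhex-4-yn-1-yl (2Z)-2-methylbut-2-enoate
Product: 17 (1R,3R)-6,6-diethoxy-3-hydroxy-1-[(2S,3R,4S)-2-[(1Z)-2-iodoprop-1-en-1-yl]-4-methyl-5-oxooxolan-3-yl]-3-methylhex-4-yn-1-yl (2Z)-2-methylbut-2-enoate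
Conditions: [Ph3PEt]I, n-BuLi, THF, 0 °C; I2, −78 °C; NaN(SiMe3)2, −78 → −20 °C; then 16, −78 → −20 °C
Reagents that add atoms: ethyltriphenylphosphonium iodide, CC[P+](c1ccccc1)(c1ccccc1)c1ccccc1.[I-]; iodine, II
Why: The Stork–Zhao-type Wittig olefination with the α-iodo ylide Ph3P=C(CH3)I gives the (Z)-2-iodoprop-1-enyl group with iodine cis to C6, which fixes the C4=C5 geometry of the target, and the salt-free low-temperature ylide is not basic enough to epimerise C6 or attack the esters.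

Step 10
Reactants: 17 (1R,3R)-6,6-diethoxy-3-hydroxy-1-[(2S,3R,4S)-2-[(1Z)-2-iodoprop-1-en-1-yl]-4-methyl-5-oxooxolan-3-yl]-3-methylhex-4-yn-1-yl (2Z)-2-methylbut-2-enoate
Product: 18 (1R,3R)-3-hydroxy-1-[(2S,3R,4S)-2-[(1Z)-2-iodoprop-1-en-1-yl]-4-methyl-5-oxooxolan-3-yl]-3-methyl-6-oxohex-4-yn-1-yl (2Z)-2-methylbut-2-enoate
Conditions: TsOH·H2O (20 mol %), acetone/H2O (10:1), rt
Reagents that add atoms: water, O
Why: Acid-catalysed acetal hydrolysis releases the ynal under conditions too mild for Meyer–Schuster rearrangement of the tertiary propargylic alcohol or for ester cleavage.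

Step 11
Reactants: 18 (1R,3R)-3-hydroxy-1-[(2S,3R,4S)-2-[(1Z)-2-iodoprop-1-en-1-yl]-4-methyl-5-oxooxolan-3-yl]-3-methyl-6-oxohex-4-yn-1-yl (2Z)-2-methylbut-2-enoate
Product: 19 (4Z,6R,7R,8R,10R,11S)-8-angeloyloxy-3,10-dihydroxygermacr-4-en-1-yn-12,6-olide (both C3 epimers)
Conditions: CrCl2 (10 equiv), NiCl2 (10 mol %), DMSO/THF (3:1), rt, syringe-pump addition to 2 mM
Reagents that add atoms: none
Why: The intramolecular Nozaki–Hiyama–Kishi reaction (nickel-catalysed activation of the vinyl iodide with retention of geometry, transmetalation to chromium, chemoselective 1,2-addition to the ynal) closes the ten-membered ring at C3–C4 under high dilution, helped by the Z-olefin, the rigid alkyne and the trans-fused lactone, and the C3 configuration is irrelevant because that carbinol is oxidised next.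

Step 12
Reactants: 19 (4Z,6R,7R,8R,10R,11S)-8-angeloyloxy-3,10-dihydroxygermacr-4-en-1-yn-12,6-olide
Product: 20 (4Z,6R,7R,8R,10R,11S)-8-angeloyloxy-10-hydroxy-3-oxogermacr-4-en-1-yn-12,6-olide
Conditions: MnO2, CH2Cl2, rt
Reagents that add atoms: none
Why: MnO2 oxidation is selective for the doubly activated (allylic and propargylic) secondary alcohol and gives the cross-conjugated ynone while the tertiary C10 alcohol cannot be oxidised.

Step 13
Reactants: 20 (4Z,6R,7R,8R,10R,11S)-8-angeloyloxy-10-hydroxy-3-oxogermacr-4-en-1-yn-12,6-olide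
Product: 22 (4Z,6R,7R,8R,10R,11S)-8-angeloyloxy-3,10-epoxy-1-oxogermacra-2,4-dien-12,6-olide (target CNP0278264.1), via β-diketone 21 (not isolated)
Conditions: (4-CF3C6H4)3PAuCl (5 mol %), AgOSO2CF3 (5 mol %), H2O (1 equiv), toluene, rt
Reagents that add atoms: water, O
Why: Proposed new method: a transannular, oxygen-transposing hydrative cycloisomerisation of a ten-membered γ-hydroxy ynone, in which the cationic monovalent gold centre activates the C1≡C2 bond, water adds at C1 (the β-carbon of the ynone) to give after protodeauration β-diketone 21, the C10 hydroxyl closes 5-exo-trig onto the C3 carbonyl and the hemiketal loses water to form the O10–C3 bond of the vinylogous ester, so that the furanone ring and the 3,10-oxygen bridge arise in one operation while C10, not being a reaction site, keeps its configuration; the closest known reaction types are the gold-catalysed cyclisation of acyclic γ-hydroxyalkynones to 3(2H)-furanones and the gold-catalysed transannular oxa-Michael closure of macrocyclic α′-hydroxy ynones, neither shown for a strained cyclodecenynone that needs carbonyl transposition.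

## Compound list

1 | (S)-5-(hydroxymethyl)furan-2(5H)-one | OC[C@H]1OC(=O)C=C1 | starting material
2 | (S)-5-{[(tert-butyldimethylsilyl)oxy]methyl}furan-2(5H)-one | CC(C)(C)[Si](C)(C)OC[C@H]1OC(=O)C=C1 | intermediate
3 | magnesium enolate: {[(2S,3S)-2-{[(tert-butyldimethylsilyl)oxy]methyl}-3-ethenyl-2,3-dihydrofuran-5-yl]oxy}magnesium bromide (vinyl trans to CH2OTBS) | CC(C)(C)[Si](C)(C)OC[C@H]1OC(O[Mg]Br)=C[C@@H]1C=C | intermediate
4 | (3S,4S,5S)-5-{[(tert-butyldimethylsilyl)oxy]methyl}-4-ethenyl-3-methyloxolan-2-one (all-trans) | CC(C)(C)[Si](C)(C)OC[C@H]1OC(=O)[C@@H](C)[C@@H]1C=C | intermediate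
5 | ozonide: (3S,4S,5S)-5-{[(tert-butyldimethylsilyl)oxy]methyl}-3-methyl-4-(1,2,4-trioxolan-3-yl)oxolan-2-one (trioxolane carbon unassigned) | CC(C)(C)[Si](C)(C)OC[C@H]1OC(=O)[C@@H](C)[C@@H]1C2OCOO2 | intermediate
6 | (2S,3S,4S)-2-{[(tert-butyldimethylsilyl)oxy]methyl}-4-methyl-5-oxooxolane-3-carbaldehyde | CC(C)(C)[Si](C)(C)OC[C@H]1OC(=O)[C@@H](C)[C@@H]1C=O | intermediate
7 | acetone | CC(C)=O | starting material
8 | (3S,4R,5S)-5-{[(tert-butyldimethylsilyl)oxy]methyl}-4-[(1R)-1-hydroxy-3-oxobutyl]-3-methyloxolan-2-one | CC(C)(C)[Si](C)(C)OC[C@H]1OC(=O)[C@@H](C)[C@@H]1[C@H](O)CC(C)=O | intermediate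
9 | 3,3-diethoxyprop-1-yne | C#CC(OCC)OCC | starting material
10 | (3,3-diethoxyprop-1-yn-1-yl)magnesium bromide | CCOC(OCC)C#C[Mg]Br | intermediate
11 | (3S,4R,5S)-5-{[(tert-butyldimethylsilyl)oxy]methyl}-4-[(1R,3R)-6,6-diethoxy-1,3-dihydroxy-3-methylhex-4-yn-1-yl]-3-methyloxolan-2-one | CC(C)(C)[Si](C)(C)OC[C@H]1OC(=O)[C@@H](C)[C@@H]1[C@H](O)C[C@@](C)(O)C#CC(OCC)OCC | intermediate
12 | angelic acid, (2Z)-2-methylbut-2-enoic acid | C/C=C(/C)C(=O)O | starting material
13 | mixed anhydride: (2Z)-2-methylbut-2-enoic 2,4,6-trichlorobenzoic anhydride | C/C=C(/C)C(=O)OC(=O)c1c(Cl)cc(Cl)cc1Cl | intermediate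
14 | (1R,3R)-1-[(2S,3R,4S)-2-{[(tert-butyldimethylsilyl)oxy]methyl}-4-methyl-5-oxooxolan-3-yl]-6,6-diethoxy-3-hydroxy-3-methylhex-4-yn-1-yl (2Z)-2-methylbut-2-enoate | CC(C)(C)[Si](C)(C)OC[C@H]1OC(=O)[C@@H](C)[C@@H]1[C@H](OC(=O)/C(C)=C\C)C[C@@](C)(O)C#CC(OCC)OCC | intermediate
15 | (1R,3R)-6,6-diethoxy-3-hydroxy-1-[(2S,3R,4S)-2-(hydroxymethyl)-4-methyl-5-oxooxolan-3-yl]-3-methylhex-4-yn-1-yl (2Z)-2-methylbut-2-enoate | OC[C@H]1OC(=O)[C@@H](C)[C@@H]1[C@H](OC(=O)/C(C)=C\C)C[C@@](C)(O)C#CC(OCC)OCC | intermediate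
16 | (1R,3R)-6,6-diethoxy-1-[(2S,3R,4S)-2-formyl-4-methyl-5-oxooxolan-3-yl]-3-hydroxy-3-methylhex-4-yn-1-yl (2Z)-2-methylbut-2-enoate | O=C[C@H]1OC(=O)[C@@H](C)[C@@H]1[C@H](OC(=O)/C(C)=C\C)C[C@@](C)(O)C#CC(OCC)OCC | intermediate
17 | (1R,3R)-6,6-diethoxy-3-hydroxy-1-[(2S,3R,4S)-2-[(1Z)-2-iodoprop-1-en-1-yl]-4-methyl-5-oxooxolan-3-yl]-3-methylhex-4-yn-1-yl (2Z)-2-methylbut-2-enoate | I/C(C)=C\[C@H]1OC(=O)[C@@H](C)[C@@H]1[C@H](OC(=O)/C(C)=C\C)C[C@@](C)(O)C#CC(OCC)OCC | intermediate
18 | (1R,3R)-3-hydroxy-1-[(2S,3R,4S)-2-[(1Z)-2-iodoprop-1-en-1-yl]-4-methyl-5-oxooxolan-3-yl]-3-methyl-6-oxohex-4-yn-1-yl (2Z)-2-methylbut-2-enoate | I/C(C)=C\[C@H]1OC(=O)[C@@H](C)[C@@H]1[C@H](OC(=O)/C(C)=C\C)C[C@@](C)(O)C#CC=O | intermediate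
19 | (4Z,6R,7R,8R,10R,11S)-8-angeloyloxy-3,10-dihydroxygermacr-4-en-1-yn-12,6-olide, ten-membered enynol, both C3 epimers | C/C=C(/C)C(=O)O[C@@H]1C[C@@](C)(O)C#CC(O)/C(C)=C\[C@H]2OC(=O)[C@@H](C)[C@@H]21 | intermediate
20 | (4Z,6R,7R,8R,10R,11S)-8-angeloyloxy-10-hydroxy-3-oxogermacr-4-en-1-yn-12,6-olide, ten-membered γ-hydroxy ynone | C/C=C(/C)C(=O)O[C@@H]1C[C@@](C)(O)C#CC(=O)/C(C)=C\[C@H]2OC(=O)[C@@H](C)[C@@H]21 | intermediate
21 | β-diketone: (4Z,6R,7R,8R,10R,11S)-8-angeloyloxy-10-hydroxy-1,3-dioxogermacr-4-en-12,6-olide | C/C=C(/C)C(=O)O[C@@H]1C[C@@](C)(O)C(=O)CC(=O)/C(C)=C\[C@H]2OC(=O)[C@@H](C)[C@@H]21 | intermediate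
22 | (4Z,6R,7R,8R,10R,11S)-8-angeloyloxy-3,10-epoxy-1-oxogermacra-2,4-dien-12,6-olide, CNP0278264.1 | C/C=C(/C)C(=O)O[C@@H]1C[C@@]2(C)OC(=CC2=O)/C(C)=C\[C@H]2OC(=O)[C@@H](C)[C@@H]21 | target

## Step count and risks

Total step count: 13. Longest linear sequence: 13 steps (1 → 22); compounds 7, 9 and 12 enter as bought.

The three steps most likely to fail:

**Step 4 (proline aldol).** Aldehyde 6 is a β-acyloxy aldehyde with an α-stereocentre, so amine-induced E1cB opening of the lactone or mismatched induction could erode yield or selectivity. The fallback sets out from 6 and comes back at 8. Aldehyde 6 is allylated under reagent control with the B-methallylborane (+)-Ipc2B–CH2C(CH3)=CH2 (from (+)-Ipc2BOMe and CH2=C(CH3)CH2MgCl; Et2O, −78 °C; ethanolamine work-up). This Brown allylboration attacks the Re face without forming an enamine or enolate and gives the homoallylic alcohol F1 with (8R) configuration. Ozonolysis of its 1,1-disubstituted alkene (O3, CH2Cl2, −78 °C; Me2S) then gives β-hydroxy ketone 8.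

**Step 11 (ten-membered ring closure).** Oligomerisation or reduction of the ynal could win over cyclisation. The fallback sets out from 8 and comes back at 20; it changes both the ring-closing reaction and the source of C3.
- Ketone 8 is treated with HC≡CMgBr under the conditions of step 5 to give the terminal-alkyne diol F2.
- The operations of steps 6 to 9 (mixed anhydride 13; HF·pyridine; Dess–Martin periodinane; Ph3P=C(CH3)I) convert it in turn into the angelate F3, the primary alcohol F4, the aldehyde F5 and the (Z)-vinyl iodide F6.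
- The ring is then closed by a carbonylative Sonogashira macrocyclisation (PdCl2(PPh3)2 5 mol %, CO 1 atm, Et3N, THF, 50 °C, slow addition to 2 mM). The vinylpalladium iodide inserts CO, the acylpalladium is captured by the terminal alkyne, and ynone 20 forms directly with CO as C3.

This closure is untested for a strained ten-membered ynone, which is why it is held in reserve.

**Step 13 (the proposed new step).** Meyer–Schuster rearrangement of the tertiary propargylic alcohol, hydration at C2, or catalyst inhibition could compete. The fallback uses known chemistry, sets out from 20 and comes back at 22. Ynone 20 is stirred with Et2NH (THF, rt); conjugate addition at C1 gives the (E)-enaminone F7. Treatment with aqueous oxalic acid (THF, rt) lets the C10 hydroxyl attack the C3 carbonyl, water is lost, and hydrolysis of the resulting 3-iminiofuran releases furanone 22. This is the classical amine-mediated conversion of γ-hydroxy ynones into 3(2H)-furanones.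

Further compounds

F1 | step 4 | homoallylic alcohol, (3S,4R,5S)-5-{[(tert-butyldimethylsilyl)oxy]methyl}-4-[(1R)-1-hydroxy-3-methylbut-3-en-1-yl]-3-methyloxolan-2-one | CC(C)(C)[Si](C)(C)OC[C@H]1OC(=O)[C@@H](C)[C@@H]1[C@H](O)CC(C)=C
F2 | step 11 | terminal-alkyne diol, (3S,4R,5S)-5-{[(tert-butyldimethylsilyl)oxy]methyl}-4-[(1R,3R)-1,3-dihydroxy-3-methylpent-4-yn-1-yl]-3-methyloxolan-2-one | CC(C)(C)[Si](C)(C)OC[C@H]1OC(=O)[C@@H](C)[C@@H]1[C@H](O)C[C@@](C)(O)C#C
F3 | step 11 | angelate, (1R,3R)-1-[(2S,3R,4S)-2-{[(tert-butyldimethylsilyl)oxy]methyl}-4-methyl-5-oxooxolan-3-yl]-3-hydroxy-3-methylpent-4-yn-1-yl (2Z)-2-methylbut-2-enoate | CC(C)(C)[Si](C)(C)OC[C@H]1OC(=O)[C@@H](C)[C@@H]1[C@H](OC(=O)/C(C)=C\C)C[C@@](C)(O)C#C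
F4 | step 11 | primary alcohol, (1R,3R)-3-hydroxy-1-[(2S,3R,4S)-2-(hydroxymethyl)-4-methyl-5-oxooxolan-3-yl]-3-methylpent-4-yn-1-yl (2Z)-2-methylbut-2-enoate | OC[C@H]1OC(=O)[C@@H](C)[C@@H]1[C@H](OC(=O)/C(C)=C\C)C[C@@](C)(O)C#C
F5 | step 11 | aldehyde, (1R,3R)-1-[(2S,3R,4S)-2-formyl-4-methyl-5-oxooxolan-3-yl]-3-hydroxy-3-methylpent-4-yn-1-yl (2Z)-2-methylbut-2-enoate | O=C[C@H]1OC(=O)[C@@H](C)[C@@H]1[C@H](OC(=O)/C(C)=C\C)C[C@@](C)(O)C#C
F6 | step 11 | (Z)-vinyl iodide, (1R,3R)-3-hydroxy-1-[(2S,3R,4S)-2-[(1Z)-2-iodoprop-1-en-1-yl]-4-methyl-5-oxooxolan-3-yl]-3-methylpent-4-yn-1-yl (2Z)-2-methylbut-2-enoate | I/C(C)=C\[C@H]1OC(=O)[C@@H](C)[C@@H]1[C@H](OC(=O)/C(C)=C\C)C[C@@](C)(O)C#C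
F7 | step 13 | (E)-enaminone, (1E,4Z,6R,7R,8R,10R,11S)-8-angeloyloxy-1-(diethylamino)-10-hydroxy-3-oxogermacra-1,4-dien-12,6-olide | C/C=C(/C)C(=O)O[C@@H]1C[C@@](C)(O)/C(N(CC)CC)=C\C(=O)/C(C)=C\[C@H]2OC(=O)[C@@H](C)[C@@H]21
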